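**Retrosynthetic overview**

1. The target is traced back, by desilylation, acetylation at O6, a B-alkyl Suzuki–Miyaura coupling with 4-bromofuran-2(5H)-one and C11 homologation, to bicyclic ester 19, in which C11 is an ester on C9.
2. Ring B is a cyclohexene with oxygen on C6, the C8=C9 double bond across the ring, and the carbon branch C11 on C9. With C11 as an ester, C10 is the β-carbon of an enoate and C7 the γ-end of its dienolate, so ring B maps onto a C7=C8–C9=C10 dienoate plus a C5=C6 silyl enol ether.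
3. Cutting C5–C10 and C6–C7 opens both rings to the open-chain triene 17; in the forward sense ring A closes first (C5–C10), then ring B (C6–C7), in one operation.
4. 17 comes from ynoate 11 by syn-carbocupration/iodination (fixes the C9=C10 geometry), oxidative cleavage of an allyl group to the C6 aldehyde, Suzuki coupling and enol silylation.
5. 11 comes from lactone 1 (C19, C4, C3, C2, C1): methylation then allylation anti to CH2OTr sets C4, and an orthopropiolate acetylide displaces a C1 triflate.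

Key step: step 12

Remarks on the chemistry: atoms are numbered as in the labdane skeleton (C1–C20). Enol ether 17 is carried on as its E/Z mixture, because C6 is expected to be fixed only after the first C–C bond has formed. Compounds 1, 8, 15 and 23 are taken as commercial. TBS = tert-butyldimethylsilyl, TES = triethylsilyl, Tr = trityl.

**Route**

Step 1
Reactants: 1 (S)-5-(hydroxymethyl)dihydrofuran-2(3H)-one
Product: 2 (S)-5-[(trityloxy)methyl]dihydrofuran-2(3H)-one
Conditions: TrCl, Et3N, DMAP (cat.), CH2Cl2, rt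
Reagents that add atoms: trityl chloride, ClC(c1ccccc1)(c1ccccc1)c1ccccc1
Why: Tritylation of the primary alcohol puts a bulky group on the γ-carbon (C2) that will shield one face of the lactone enolate; no stereocentre is touched.

Step 2
Reactants: 2 (S)-5-[(trityloxy)methyl]dihydrofuran-2(3H)-one
Product: 3 (5S)-3-methyl-5-[(trityloxy)methyl]dihydrofuran-2(3H)-one (C3 epimers)
Conditions: LiN(i-Pr)2, THF, −78 °C; MeI
Reagents that add atoms: iodomethane, CI
Why: Lactone enolate alkylation brings in C18; the new centre is planarised again in step 3, so its configuration does not matter.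

Step 3
Reactants: 3 (5S)-3-methyl-5-[(trityloxy)methyl]dihydrofuran-2(3H)-one
Product: 4 (3R,5S)-3-allyl-3-methyl-5-[(trityloxy)methyl]dihydrofuran-2(3H)-one
Conditions: LiN(i-Pr)2, THF, −78 °C; allyl bromide, DMPU, −78 → −40 °C
Reagents that add atoms: allyl bromide, C=CCBr
Why: Second enolate alkylation: the planar α-methyl enolate should take allyl bromide on the face anti to the γ-CH2OTr group (1,3-induction in γ-substituted butyrolactone enolates), which sets quaternary C4 with allyl trans to CH2OTr.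

Step 4
Reactants: 4 (3R,5S)-3-allyl-3-methyl-5-[(trityloxy)methyl]dihydrofuran-2(3H)-one
Product: 5 (2S,4R)-4-(hydroxymethyl)-4-methyl-1-(trityloxy)hept-6-en-2-ol
Conditions: LiAlH4, THF, 0 °C → rt
Reagents that add atoms: none
Why: Hydride reduction of the lactone opens it to the C2/C19 diol and brings C19 to the alcohol level without touching C2 or C4.

Step 5
Reactants: 5 (2S,4R)-4-(hydroxymethyl)-4-methyl-1-(trityloxy)hept-6-en-2-ol
Product: 6 (2S,4R)-2-(TBS-oxy)-4-[(TBS-oxy)methyl]-4-methyl-1-(trityloxy)hept-6-ene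
Conditions: TBSOTf, 2,6-lutidine, CH2Cl2, −78 → 0 °C
Reagents that add atoms: tert-butyldimethylsilyl triflate, CC(C)(C)[Si](C)(C)OS(=O)(=O)C(F)(F)F
Why: Silylation of both hydroxyls gives O2 and O19 the same group, which is inert to the later silyl Lewis acid and comes off together at the end.

Step 6
Reactants: 6 (2S,4R)-2-(TBS-oxy)-4-[(TBS-oxy)methyl]-4-methyl-1-(trityloxy)hept-6-ene
Product: 7 (2S,4R)-2-(TBS-oxy)-4-[(TBS-oxy)methyl]-4-methylhept-6-en-1-ol
Conditions: BCl3, CH2Cl2, −30 °C; aq. NaHCO3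
Reagents that add atoms: none
Why: Lewis-acid detritylation: the trityl ether ionises to the stabilised trityl cation much faster than a TBS ether is attacked at this temperature, so only O1 should be freed.

Step 7
Reactants: 7 (2S,4R)-2-(TBS-oxy)-4-[(TBS-oxy)methyl]-4-methylhept-6-en-1-ol and 8 3,3,3-triethoxyprop-1-yne
Product: 11 ethyl (5R,7R)-5-(TBS-oxy)-7-[(TBS-oxy)methyl]-7-methyldec-9-en-2-ynoate, via primary triflate 9 (not isolated), via orthoester alkyne 10 (not isolated)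
Conditions: Tf2O, 2,6-lutidine, CH2Cl2, −78 °C, pentane filtration; lithium acetylide of 8 (n-BuLi, THF, −78 °C), DMPU, −78 → −20 °C; AcOH/THF/H2O, rt
Reagents that add atoms: water, O
Why: Acetylide alkylation (SN2 at the primary triflate) forms C1–C10 without touching C2; the orthoester is a non-electrophilic propiolate equivalent that hydrolyses to the ethyl ester (C11) on mild acid work-up.

Step 8
Reactants: 11 ethyl (5R,7R)-5-(TBS-oxy)-7-[(TBS-oxy)methyl]-7-methyldec-9-en-2-ynoate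
Product: 13 ethyl (2E,5S,7R)-5-(TBS-oxy)-7-[(TBS-oxy)methyl]-2-iodo-3,7-dimethyldeca-2,9-dienoate, via alkenyl(methyl)cuprate 12 (not isolated)
Conditions: Me2CuLi (from CuI, 2 MeLi), THF, −78 °C; I2, THF, −78 °C
Reagents that add atoms: lithium dimethylcuprate, [Li+].C[Cu-]C; iodine, II
Why: Syn-carbocupration (conjugate addition) of the ynoate brings in C20, and iodinolysis of the alkenylcopper with retention at −78 °C should place iodine cis to the new methyl, so the C1 tether ends up cis to the ester.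

Step 9
Reactants: 13 ethyl (2E,5S,7R)-5-(TBS-oxy)-7-[(TBS-oxy)methyl]-2-iodo-3,7-dimethyldeca-2,9-dienoate
Product: 14 ethyl (2E,5S,7S)-5-(TBS-oxy)-7-[(TBS-oxy)methyl]-2-iodo-3,7-dimethyl-9-oxonon-2-enoate
Conditions: OsO4 (cat.), NaIO4, 2,6-lutidine, dioxane/H2O, rt
Reagents that add atoms: sodium periodate (oxygen source through the OsO4 cycle), [Na+].[O-]I(=O)(=O)=O
Why: Lemieux–Johnson cleavage: the monosubstituted alkene is dihydroxylated far faster than the electron-poor, tetrasubstituted iodoenoate, which unmasks the C6 aldehyde.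

Step 10
Reactants: 14 ethyl (2E,5S,7S)-5-(TBS-oxy)-7-[(TBS-oxy)methyl]-2-iodo-3,7-dimethyl-9-oxonon-2-enoate and 15 4,4,5,5-tetramethyl-2-(prop-1-en-2-yl)-1,3,2-dioxaborolane
Product: 16 ethyl (2Z,5R,7S)-5-(TBS-oxy)-7-[(TBS-oxy)methyl]-3,7-dimethyl-9-oxo-2-(prop-1-en-2-yl)non-2-enoate
Conditions: PdCl2(dppf) (cat.), K3PO4, THF/H2O, 50 °C
Reagents that add atoms: none
Why: Suzuki–Miyaura coupling of the alkenyl iodide proceeds with retention of alkene geometry and installs C7, C8 and C17; the aldehyde is tolerated.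

Step 11
Reactants: 16 ethyl (2Z,5R,7S)-5-(TBS-oxy)-7-[(TBS-oxy)methyl]-3,7-dimethyl-9-oxo-2-(prop-1-en-2-yl)non-2-enoate
Product: 17 ethyl (2Z,5R,7S)-5-(TBS-oxy)-7-[(TBS-oxy)methyl]-3,7-dimethyl-2-(prop-1-en-2-yl)-9-(TES-oxy)nona-2,8-dienoate (8E/8Z mixture)
Conditions: TESOTf, Et3N, CH2Cl2, −78 → 0 °C; filtration through Et3N-deactivated silica
Reagents that add atoms: triethylsilyl triflate, CC[Si](CC)(CC)OS(=O)(=O)C(F)(F)F
Why: Soft enolisation/O-silylation of the aldehyde (enolisable only towards C5) gives the C5=C6 silyl enol ether; the ester has no α-hydrogen.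

Step 12
Reactants: 17 ethyl (2Z,5R,7S)-5-(TBS-oxy)-7-[(TBS-oxy)methyl]-3,7-dimethyl-2-(prop-1-en-2-yl)-9-(TES-oxy)nona-2,8-dienoate (8E/8Z mixture)
Product: 19 ethyl 2α,19-bis(TBS-oxy)-6α-(TES-oxy)-12,13,14,15,16-pentanorlabd-8-en-11-oate (5α-H; 10β-CH3), via ring-A oxocarbenium silyl ketene acetal 18 (not isolated)
Conditions: HNTf2 (10 mol%), CH2Cl2, −78 → −40 °C; Et3N quench
Reagents that add atoms: none
Why: Proposed new method: HNTf2 should protodesilylate a trace of 17 to Et3SiNTf2, which silylates the ester carbonyl; enol ether carbon C5 then adds to the strongly electrophilic C10 (Mukaiyama–Michael) and the silyloxocarbenium ion at C6 of 18 is captured by C7, the γ-carbon of the silyl dienol ether, with return of the silyl cation (vinylogous Mukaiyama aldol), so the whole is a polar, stepwise inverse-electron-demand [4+2] annulation whose closest known relatives are the HNTf2- or EtAlCl2-catalysed Michael–aldol ([2+2]) reactions of silyl enol ethers with acrylates, which keep the silyloxy group, and the thermal inverse-demand Diels–Alder reactions of 2-alkoxycarbonyl dienes with enol ethers. Ring A closes in the 6-(enolexo)-exo-trig mode and ring B in the 6-(enolendo)-exo-trig mode. C5 and C10 are set in a chair-like ring-A transition state in which the C2 silyloxy group, the C6 arm and the bulky dienyl ester are equatorial and only the C10 methyl and the C19 arm (fixed by C4) are axial, which should give the trans ring fusion in the correct sense relative to C2 and C4. C6 is set in the second closure, where the silyloxy group takes the equatorial (α) position to avoid the axial C19 and C20 groups, and because the C5–C6 bond rotates freely in 18 both enol ether isomers should converge on the same product. The step needs attack through C7 and not C9, and through carbon and not the carbonyl oxygen: C9 is fully substituted, a cyclobutane would carry two adjacent quaternary carbons and would reopen as a donor–acceptor cyclobutane under the same catalyst, and an ester at C11 disfavours the oxa-[4+2] mode.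

Step 13
Reactants: 19 ethyl 2α,19-bis(TBS-oxy)-6α-(TES-oxy)-12,13,14,15,16-pentanorlabd-8-en-11-oate
Product: 20 2α,19-bis(TBS-oxy)-6α-(TES-oxy)-12,13,14,15,16-pentanorlabd-8-en-11-ol
Conditions: i-Bu2AlH (DIBAL-H), CH2Cl2, −78 → 0 °C; aq. KNaC4H4O6
Reagents that add atoms: none
Why: 1,2-Reduction of the conjugated ester gives the C11 allylic alcohol; the silyl ethers are inert.

Step 14
Reactants: 20 2α,19-bis(TBS-oxy)-6α-(TES-oxy)-12,13,14,15,16-pentanorlabd-8-en-11-ol
Product: 21 2α,19-bis(TBS-oxy)-6α-(TES-oxy)-12,13,14,15,16-pentanorlabd-8-en-11-al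
Conditions: Dess–Martin periodinane, NaHCO3, CH2Cl2, rt
Reagents that add atoms: none
Why: Dess–Martin oxidation of the hindered primary allylic alcohol to the enal under buffered conditions that spare the TES ether.

Step 15
Reactants: 21 2α,19-bis(TBS-oxy)-6α-(TES-oxy)-12,13,14,15,16-pentanorlabd-8-en-11-al
Product: 22 2α,19-bis(TBS-oxy)-6α-(TES-oxy)-13,14,15,16-tetranorlabda-8,11-diene
Conditions: Ph3PCH3Br, KN(SiMe3)2, THF, 0 °C → rt
Reagents that add atoms: methyltriphenylphosphonium bromide (as its ylide), C[P+](c1ccccc1)(c1ccccc1)c1ccccc1.[Br-]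
Why: Wittig methylenation adds C12; O6 is silylated, so no alkoxide can trigger a retro-vinylogous-aldol opening of ring B.

Step 16
Reactants: 22 2α,19-bis(TBS-oxy)-6α-(TES-oxy)-13,14,15,16-tetranorlabda-8,11-diene and 23 4-bromofuran-2(5H)-one
Product: 25 2α,19-bis(TBS-oxy)-6α-(TES-oxy)labda-8,13-dien-15,16-olide, via C12 alkyl-9-BBN borane 24 (not isolated)
Conditions: 9-BBN, THF, 0 °C → rt; then 23, PdCl2(dppf) (cat.), AsPh3, aq. K3PO4, DMF, rt
Reagents that add atoms: none
Why: Anti-Markovnikov hydroboration at the only unhindered (monosubstituted) alkene, then B-alkyl Suzuki–Miyaura coupling with the β-bromobutenolide, forms C12–C13; the tetrasubstituted C8=C9 bond does not react.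

Step 17
Reactants: 25 2α,19-bis(TBS-oxy)-6α-(TES-oxy)labda-8,13-dien-15,16-olide
Product: 26 2α,19-bis(TBS-oxy)-6α-hydroxylabda-8,13-dien-15,16-olide
Conditions: PPTS (cat.), MeOH/CH2Cl2, 0 °C
Reagents that add atoms: none
Why: Acid-catalysed methanolysis removes the TES ether, which is far more labile than the secondary and neopentyl TBS ethers, so only O6 should be freed.

Step 18
Reactants: 26 2α,19-bis(TBS-oxy)-6α-hydroxylabda-8,13-dien-15,16-olide
Product: 27 6α-acetoxy-2α,19-bis(TBS-oxy)labda-8,13-dien-15,16-olide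
Conditions: Ac2O, DMAP, pyridine, CH2Cl2, rt
Reagents that add atoms: acetic anhydride, CC(=O)OC(C)=O
Why: DMAP-catalysed acylation of the only free hydroxyl puts the acetate on O6 with retention at C6.

Step 19
Reactants: 27 6α-acetoxy-2α,19-bis(TBS-oxy)labda-8,13-dien-15,16-olide
Product: 28 CNP0231903.1 (6α-acetoxy-2α,19-dihydroxylabda-8,13-dien-15,16-olide; 2R,4S,5R,6S,10S)
Conditions: HF·pyridine, pyridine/THF, 0 °C → rt
Reagents that add atoms: none
Why: Fluoride-mediated desilylation under mildly acidic conditions frees O2 and O19 without acetate cleavage or migration and without harm to the butenolide.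

**Compound list**

1 | (S)-5-(hydroxymethyl)dihydrofuran-2(3H)-one | OC[C@@H]1CCC(=O)O1 | starting material
2 | (S)-5-[(trityloxy)methyl]dihydrofuran-2(3H)-one | C(c1ccccc1)(c1ccccc1)(c1ccccc1)OC[C@@H]2CCC(=O)O2 | intermediate
3 | (5S)-3-methyl-5-[(trityloxy)methyl]dihydrofuran-2(3H)-one, C3 epimers | C(c1ccccc1)(c1ccccc1)(c1ccccc1)OC[C@@H]2CC(C)C(=O)O2 | intermediate
4 | (3R,5S)-3-allyl-3-methyl-5-[(trityloxy)methyl]dihydrofuran-2(3H)-one (allyl trans to CH2OTr) | C(c1ccccc1)(c1ccccc1)(c1ccccc1)OC[C@@H]2C[C@@](C)(CC=C)C(=O)O2 | intermediate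
5 | (2S,4R)-4-(hydroxymethyl)-4-methyl-1-(trityloxy)hept-6-en-2-ol | C(c1ccccc1)(c1ccccc1)(c1ccccc1)OC[C@@H](O)C[C@](C)(CO)CC=C | intermediate
6 | (2S,4R)-2-(TBS-oxy)-4-[(TBS-oxy)methyl]-4-methyl-1-(trityloxy)hept-6-ene | C(c1ccccc1)(c1ccccc1)(c1ccccc1)OC[C@@H](O[Si](C)(C)C(C)(C)C)C[C@](C)(CO[Si](C)(C)C(C)(C)C)CC=C | intermediate
7 | (2S,4R)-2-(TBS-oxy)-4-[(TBS-oxy)methyl]-4-methylhept-6-en-1-ol | OC[C@@H](O[Si](C)(C)C(C)(C)C)C[C@](C)(CO[Si](C)(C)C(C)(C)C)CC=C | intermediate
8 | 3,3,3-triethoxyprop-1-yne | C#CC(OCC)(OCC)OCC | starting material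
9 | trifluoromethanesulfonate of 7 (C1 triflate) | FC(F)(F)S(=O)(=O)OC[C@@H](O[Si](C)(C)C(C)(C)C)C[C@](C)(CO[Si](C)(C)C(C)(C)C)CC=C | intermediate (not isolated)
10 | (5R,7R)-5-(TBS-oxy)-7-[(TBS-oxy)methyl]-1,1,1-triethoxy-7-methyldec-9-en-2-yne | CCOC(OCC)(OCC)C#CC[C@@H](O[Si](C)(C)C(C)(C)C)C[C@](C)(CO[Si](C)(C)C(C)(C)C)CC=C | intermediate (not isolated)
11 | ethyl (5R,7R)-5-(TBS-oxy)-7-[(TBS-oxy)methyl]-7-methyldec-9-en-2-ynoate | CCOC(=O)C#CC[C@@H](O[Si](C)(C)C(C)(C)C)C[C@](C)(CO[Si](C)(C)C(C)(C)C)CC=C | intermediate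
12 | lithium alkenyl(methyl)cuprate from syn addition to 11 (Cu on C9, cis to the new C10 methyl) | [Li+].CCOC(=O)/C([Cu-]C)=C(/C)C[C@@H](O[Si](C)(C)C(C)(C)C)C[C@](C)(CO[Si](C)(C)C(C)(C)C)CC=C | intermediate (not isolated)
13 | ethyl (2E,5S,7R)-5-(TBS-oxy)-7-[(TBS-oxy)methyl]-2-iodo-3,7-dimethyldeca-2,9-dienoate | CCOC(=O)/C(I)=C(/C)C[C@@H](O[Si](C)(C)C(C)(C)C)C[C@](C)(CO[Si](C)(C)C(C)(C)C)CC=C | intermediate
14 | ethyl (2E,5S,7S)-5-(TBS-oxy)-7-[(TBS-oxy)methyl]-2-iodo-3,7-dimethyl-9-oxonon-2-enoate | CCOC(=O)/C(I)=C(/C)C[C@@H](O[Si](C)(C)C(C)(C)C)C[C@](C)(CO[Si](C)(C)C(C)(C)C)CC=O | intermediate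
15 | 4,4,5,5-tetramethyl-2-(prop-1-en-2-yl)-1,3,2-dioxaborolane | CC(=C)B1OC(C)(C)C(C)(C)O1 | starting material
16 | ethyl (2Z,5R,7S)-5-(TBS-oxy)-7-[(TBS-oxy)methyl]-3,7-dimethyl-9-oxo-2-(prop-1-en-2-yl)non-2-enoate | CCOC(=O)/C(C(C)=C)=C(/C)C[C@@H](O[Si](C)(C)C(C)(C)C)C[C@](C)(CO[Si](C)(C)C(C)(C)C)CC=O | intermediate
17 | ethyl (2Z,5R,7S)-5-(TBS-oxy)-7-[(TBS-oxy)methyl]-3,7-dimethyl-2-(prop-1-en-2-yl)-9-(TES-oxy)nona-2,8-dienoate, 8E/8Z mixture | CCOC(=O)/C(C(C)=C)=C(/C)C[C@@H](O[Si](C)(C)C(C)(C)C)C[C@](C)(CO[Si](C)(C)C(C)(C)C)C=CO[Si](CC)(CC)CC | intermediate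
18 | ring-A-closed silyl ketene acetal with a C6 silyloxocarbenium ion, triflimide salt (C5–C10 bond formed, C6 arm and dienyl unit trans) | CCOC(O[Si](CC)(CC)CC)=C(C(C)=C)[C@@]1(C)C[C@@H](O[Si](C)(C)C(C)(C)C)C[C@](C)(CO[Si](C)(C)C(C)(C)C)[C@@H]1C=[O+][Si](CC)(CC)CC.FC(F)(F)S(=O)(=O)[N-]S(=O)(=O)C(F)(F)F | intermediate (not isolated)
19 | ethyl 2α,19-bis(TBS-oxy)-6α-(TES-oxy)-12,13,14,15,16-pentanorlabd-8-en-11-oate (5α-H, 10β-CH3) | CC[Si](CC)(CC)O[C@H]1CC(C)=C(C(=O)OCC)[C@@]2(C)C[C@@H](O[Si](C)(C)C(C)(C)C)C[C@](C)(CO[Si](C)(C)C(C)(C)C)[C@H]12 | intermediate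
20 | 2α,19-bis(TBS-oxy)-6α-(TES-oxy)-12,13,14,15,16-pentanorlabd-8-en-11-ol | CC[Si](CC)(CC)O[C@H]1CC(C)=C(CO)[C@@]2(C)C[C@@H](O[Si](C)(C)C(C)(C)C)C[C@](C)(CO[Si](C)(C)C(C)(C)C)[C@H]12 | intermediate
21 | 2α,19-bis(TBS-oxy)-6α-(TES-oxy)-12,13,14,15,16-pentanorlabd-8-en-11-al | CC[Si](CC)(CC)O[C@H]1CC(C)=C(C=O)[C@@]2(C)C[C@@H](O[Si](C)(C)C(C)(C)C)C[C@](C)(CO[Si](C)(C)C(C)(C)C)[C@H]12 | intermediate
22 | 2α,19-bis(TBS-oxy)-6α-(TES-oxy)-13,14,15,16-tetranorlabda-8,11-diene | CC[Si](CC)(CC)O[C@H]1CC(C)=C(C=C)[C@@]2(C)C[C@@H](O[Si](C)(C)C(C)(C)C)C[C@](C)(CO[Si](C)(C)C(C)(C)C)[C@H]12 | intermediate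
23 | 4-bromofuran-2(5H)-one | BrC1=CC(=O)OC1 | starting material
24 | 9-[2α,19-bis(TBS-oxy)-6α-(TES-oxy)-13,14,15,16-tetranorlabd-8-en-12-yl]-9-borabicyclo[3.3.1]nonane | CC[Si](CC)(CC)O[C@H]1CC(C)=C(CCB2C3CCCC2CCC3)[C@@]2(C)C[C@@H](O[Si](C)(C)C(C)(C)C)C[C@](C)(CO[Si](C)(C)C(C)(C)C)[C@H]12 | intermediate (not isolated)
25 | 2α,19-bis(TBS-oxy)-6α-(TES-oxy)labda-8,13-dien-15,16-olide | CC[Si](CC)(CC)O[C@H]1CC(C)=C(CCC2=CC(=O)OC2)[C@@]2(C)C[C@@H](O[Si](C)(C)C(C)(C)C)C[C@](C)(CO[Si](C)(C)C(C)(C)C)[C@H]12 | intermediate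
26 | 2α,19-bis(TBS-oxy)-6α-hydroxylabda-8,13-dien-15,16-olide | O[C@H]1CC(C)=C(CCC2=CC(=O)OC2)[C@@]2(C)C[C@@H](O[Si](C)(C)C(C)(C)C)C[C@](C)(CO[Si](C)(C)C(C)(C)C)[C@H]12 | intermediate
27 | 6α-acetoxy-2α,19-bis(TBS-oxy)labda-8,13-dien-15,16-olide | CC(=O)O[C@H]1CC(C)=C(CCC2=CC(=O)OC2)[C@@]2(C)C[C@@H](O[Si](C)(C)C(C)(C)C)C[C@](C)(CO[Si](C)(C)C(C)(C)C)[C@H]12 | intermediate
28 | CNP0231903.1, 6α-acetoxy-2α,19-dihydroxylabda-8,13-dien-15,16-olide (2R,4S,5R,6S,10S) | CC(=O)O[C@H]1CC(C)=C(CCC2=CC(=O)OC2)[C@@]2(C)C[C@@H](O)C[C@](C)(CO)[C@H]12 | target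

**Step count and risks**

Total step count: 19. Longest linear sequence: 19 steps (from 1).

Steps most likely to fail:

1. Step 12 (proposed new method). Ring A must close between two neopentyl-type carbons (C5 and C10). If this is slow, protodesilylation of the enol ether back to 16 or closure of the oxocarbenium ion through C9 to a cyclobutane may take over, and the ring fusion may form cis if the C6 arm goes axial. The fallback sets out from 17 and comes back at 19, and makes the two bonds in separate, known operations. A stoichiometric TiCl4-promoted intramolecular Mukaiyama–Michael addition (CH2Cl2, −78 °C, aqueous work-up) should give the ring-A ester aldehyde F1, in which only C5–C10 has formed. Treating it with KOt-Bu in t-BuOH/THF (reversible intramolecular vinylogous aldol addition of the ester dienolate through C7, under thermodynamic control at C5 and C6) should give the bicyclic C6 alcohol F2. TESOTf/2,6-lutidine then returns 19.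

2. Step 7. Displacement of the β-silyloxy triflate may lose to elimination or to O2→O1 silyl migration, and the orthoester acetylide may react sluggishly. The fallback sets out from 5 and comes back at 11, and replaces the displacement by an epoxide opening. TBSCl/imidazole (DMF, 0 °C) should silylate only the primary C19 hydroxyl to give the mono-silyl ether F3. BCl3 detritylation gives the 1,2-diol F4. NaH/N-tosylimidazole closes the terminal epoxide F5 with retention at C2. Lithiated ethyl propiolate with BF3·OEt2 (THF, −78 °C) opens it at C1 to the hydroxy ynoate F6. TBSOTf/2,6-lutidine then gives 11.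

3. Step 16. Hydroboration of the vinyl group, which is flanked by quaternary C10 and the C8 methyl, may be slow or unselective, and base-induced decomposition of the bromobutenolide may outrun transmetalation. The fallback sets out from 20 and comes back at 25, and builds the butenolide ring on the side chain. Appel bromination (CBr4, PPh3) gives the allylic bromide F7. γ-Alkylation with the dianion of ethyl acetoacetate (NaH, then n-BuLi, THF, 0 °C) gives the β-keto ester F8. Chelation-controlled Z-selective enol triflation (Tf2O, aq. LiOH, toluene) gives the (Z)-enol triflate F9. Stille hydroxymethylation with Bu3SnCH2OH (Pd(PPh3)4, LiCl, dioxane, 90 °C) with lactonisation in the flask returns 25.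

**Further compounds**

F1 | step 12 | ethyl 2-[ring-A cyclohexyl]-3-methylbut-3-enoate: C10 carries CH3 and the ester-bearing carbon, C5 carries CHO, C9 epimers | CCOC(=O)C(C(C)=C)[C@@]1(C)C[C@@H](O[Si](C)(C)C(C)(C)C)C[C@](C)(CO[Si](C)(C)C(C)(C)C)[C@@H]1C=O
F2 | step 12 | ethyl 2α,19-bis(TBS-oxy)-6α-hydroxy-12,13,14,15,16-pentanorlabd-8-en-11-oate | O[C@H]1CC(C)=C(C(=O)OCC)[C@@]2(C)C[C@@H](O[Si](C)(C)C(C)(C)C)C[C@](C)(CO[Si](C)(C)C(C)(C)C)[C@H]12
F3 | step 7 | (2S,4R)-4-[(TBS-oxy)methyl]-4-methyl-1-(trityloxy)hept-6-en-2-ol | C(c1ccccc1)(c1ccccc1)(c1ccccc1)OC[C@@H](O)C[C@](C)(CO[Si](C)(C)C(C)(C)C)CC=C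
F4 | step 7 | (2S,4R)-4-[(TBS-oxy)methyl]-4-methylhept-6-ene-1,2-diol | OC[C@@H](O)C[C@](C)(CO[Si](C)(C)C(C)(C)C)CC=C
F5 | step 7 | tert-butyldimethyl{[(2R)-2-methyl-2-{[(2S)-oxiran-2-yl]methyl}pent-4-en-1-yl]oxy}silane | C1O[C@H]1C[C@](C)(CO[Si](C)(C)C(C)(C)C)CC=C
F6 | step 7 | ethyl (5R,7R)-7-[(TBS-oxy)methyl]-5-hydroxy-7-methyldec-9-en-2-ynoate | CCOC(=O)C#CC[C@@H](O)C[C@](C)(CO[Si](C)(C)C(C)(C)C)CC=C
F7 | step 16 | 11-bromo-2α,19-bis(TBS-oxy)-6α-(TES-oxy)-12,13,14,15,16-pentanorlabd-8-ene | CC[Si](CC)(CC)O[C@H]1CC(C)=C(CBr)[C@@]2(C)C[C@@H](O[Si](C)(C)C(C)(C)C)C[C@](C)(CO[Si](C)(C)C(C)(C)C)[C@H]12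
F8 | step 16 | ethyl 2α,19-bis(TBS-oxy)-13-oxo-6α-(TES-oxy)-16-norlabd-8-en-15-oate | CC[Si](CC)(CC)O[C@H]1CC(C)=C(CCC(=O)CC(=O)OCC)[C@@]2(C)C[C@@H](O[Si](C)(C)C(C)(C)C)C[C@](C)(CO[Si](C)(C)C(C)(C)C)[C@H]12
F9 | step 16 | ethyl (13Z)-2α,19-bis(TBS-oxy)-6α-(TES-oxy)-13-(triflyloxy)-16-norlabda-8,13-dien-15-oate | CC[Si](CC)(CC)O[C@H]1CC(C)=C(CC/C(OS(=O)(=O)C(F)(F)F)=C/C(=O)OCC)[C@@]2(C)C[C@@H](O[Si](C)(C)C(C)(C)C)C[C@](C)(CO[Si](C)(C)C(C)(C)C)[C@H]12
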